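Two questions are put to each of the flasks alder and birch: which substance holds most of the charge at the end, and how much of it.

| setting | south-east | east | alder | birch |
|---|---|---|---|---|
| starting material | 0.40 M | 0.40 M | 0.40 M | 0.40 M |
| catalyst | 13 mM | 17 mM | 24 mM | 16 mM |
| remark | run made earlier | run made earlier |  |  |
| time |  |  | 30 min | 30 min |

| run | time / min | side product / % | starting material / % | target / % |
|---|---|---|---|---|
| south-east | 4.00 | 17.3 | 71.5 | 5.5 |
| south-east | 10.0 | 34.5 | 44.9 | 13.5 |
| south-east | 20.0 | 51.3 | 21.9 | 20.3 |
| south-east | 30.0 | 60.6 | 12.3 | 23.6 |
| east | 2.50 | 12.1 | 78.1 | 6.3 |
| east | 6.00 | 23.3 | 58.7 | 12.9 |
| east | 12.0 | 37.1 | 35.5 | 20.7 |
| east | 30.0 | 55.4 | 11.0 | 30.4 |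

(readings scatter by 0.5 percentage points)

1. which of these there is most of at the end, counted by the starting material in it, alder (side product / starting material / target)
2. which of these there is most of at the end, counted by the starting material in it, birch (side product / starting material / target)
3. amount of the one of these that there is most of at the end, in percent of the starting material charged, alder
4. amount of the one of these that there is most of at the end, in percent of the starting material charged, birch

- the analysis behind the earlier runs scatters by 0.5 percentage points, standard deviation
- a reading or a percentage of target counts all its forms, free or not
- a reading of starting material is of its free form alone

I begin with the final readings of the earlier runs. I divide side product by target and multiply by the catalyst charged, which gives 33.4 mM for the south-east run and 31.0 mM for the east run. They differ by 2.40 mM, and I take their mean as a reading of the balance catalyst, 32.2 mM, defined as the number that, divided by the catalyst charged, gives the ratio of side product to target, with the charge of starting material held at 0.40 M and the time at 30 min. It is a selectivity factor expressed as a concentration.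

From it, side product's share of the two products is the balance catalyst over the sum of the balance catalyst and the catalyst charged. That share is 57.3% in alder and 66.8% in birch.

The small correction is the remainder, the fraction of the charge in neither product. It is 15.8% in the south-east run and 14.2% in the east run. A straight line through these gives 14.6% for birch, which lies between the runs, and 11.4% for alder, which lies beyond them.

That alder step is the weak link. If I assume that the remainder decays exponentially, with a rate constant that rises in a straight line with catalyst, its logarithm runs straight with catalyst, so I redo the alder step that way and get 11.8% for alder. I therefore commit to side product at 50.5% in alder and 57.0% in birch, ahead of target and the remainder in each.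

The forecast also names side product for alder and side product for birch, at 49% and 56.7%, with target formation “roughly proportional to catalyst”. Its alder figure is below my 50.5%.

The flask gives side product holding most in both: 49.9% beside 37.6% of target, all its forms counted, in alder, and 56.7% beside 28.5% in birch.

    starting material + catalyst → catalyst + target (k = 1.60 /M/min)
    starting material → side product (k = 0.0510 /min)
    starting material + target ⇌ idle adduct, settled at all times (K = 3.90 /M)

Side product over target at the end, times the catalyst charged, is 31.9 mM for alder and 31.9 mM for birch, beside the carried 32.2 mM. A neighbouring flask repeats birch with 0.040 M of catalyst, above the balance catalyst. Its side-product share reckons as 44.6% and its remainder as 7.69%, so I get 41.2% of side product and 51.1% of target. The neighbouring flask gives 40.4% of side product and 50.7% of target, all its forms counted.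

The numbers in the tables were computed for an exercise; noise was put on by code.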